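Numbering: C1 ring ketone, C2 alkene carbon carrying C7H2OH, C3 alkene CH, C4 (O-angeloyl), C5 (isopropyl), C6 (O-tigloyl). In the cyclohexenone ring, C2=C3 is the only bond joining two carbons that are not stereocentres. Cutting it opens the ring to an octa-1,7-dien-3-one and leaves C4–C5–C6 as an intact open-chain triad.
Further cuts: C1–C2 (alkenyl metal plus C1 aldehyde), the O4–angeloyl bond, the O6–tigloyl bond together with C4–H (Tishchenko transfer), C3–C4 (vinyl plus Weinreb amide) and C5–C6 (aldol).
Forward: the chain grows C5–C6, then C3–C4, then C1–C2. Both esters are placed on the open chain, the single ring closes by metathesis in the last step but one, and only a desilylation follows.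
Stereochemistry: C5 and C6 come from a boron syn aldol under (R)-4-benzyloxazolidinone control. C4 comes from a 1,3-anti hydride transfer directed by O6. That transfer also leaves the tiglate on O6 and O4 as the only free hydroxyl for the angelate, so the two esters never compete.
The E and Z butenoate geometries are bought in with tiglaldehyde and angelic acid.

Key step: step 12

Remark: target numbering is kept for all open-chain compounds. [(4-Methoxybenzyl)oxy]acetaldehyde, tiglaldehyde, angelic acid and 2-bromoallyl alcohol are taken as purchasable. The C5 descriptor changes from R to S in step 5 only because the substituent priorities change.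

Step 1
Reactants: 1 (R)-4-benzyloxazolidin-2-one; 2 isovaleryl chloride
Product: 4 (R)-4-benzyl-3-(3-methylbutanoyl)oxazolidin-2-one, via lithium oxazolidinide 3 (not isolated)
Conditions: n-BuLi (1.0 equiv), THF, −78 °C; then 2, −78 to 0 °C
Reagents that add atoms: none
Why: N-acylation of the lithiated carbamate nitrogen with an acid chloride is the standard loading of an Evans auxiliary and does not touch the benzyl-bearing stereocentre.

Step 2
Reactants: 4 (R)-4-benzyl-3-(3-methylbutanoyl)oxazolidin-2-one; 5 [(4-methoxybenzyl)oxy]acetaldehyde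
Product: 8 (R)-4-benzyl-3-{(2R,3R)-3-hydroxy-4-[(4-methoxybenzyl)oxy]-2-(propan-2-yl)butanoyl}oxazolidin-2-one, via Z-boron enolate 6 (not isolated), via boron aldolate 7 (not isolated)
Conditions: Bu2BOTf (1.2 equiv), Et3N (1.4 equiv), CH2Cl2, 0 °C; 5, −78 to 0 °C; then pH 7 buffer, MeOH, 30% H2O2, 0 °C
Reagents that add atoms: none
Why: Evans syn aldol, in which soft enolisation gives only the Z-boron enolate 6 and a chair Zimmerman–Traxler transition state on the face away from the benzyl group, with the imide dipoles opposed, sets C5 and C6 together as the (2R,3R) syn pair.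

Step 3
Reactants: 8 aldol adduct
Product: 9 (2R,3R)-3-hydroxy-N-methoxy-4-[(4-methoxybenzyl)oxy]-N-methyl-2-(propan-2-yl)butanamide
Conditions: MeONHMe·HCl (4 equiv), AlMe3 (4 equiv), THF, −20 °C to rt; aqueous work-up
Reagents that add atoms: N,O-dimethylhydroxylamine hydrochloride, CNOC.Cl
Why: Aluminium-amide transamination (Weinreb amide synthesis), in which the free C6 hydroxyl binds aluminium and steers the amide nitrogen to the exocyclic imide carbonyl, releasing the auxiliary for reuse without epimerising C5.

Step 4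
Reactants: 9 Weinreb amide
Product: 11 (4R,5R)-5-hydroxy-6-[(4-methoxybenzyl)oxy]-4-(propan-2-yl)hex-1-en-3-one, via tetrahedral magnesium adduct 10 (not isolated)
Conditions: CH2=CHMgBr (3 equiv), THF, −78 to 0 °C; inverse quench into cold 1 M HCl
Reagents that add atoms: vinylmagnesium bromide, C=C[Mg]Br
Why: Weinreb ketone synthesis, in which the hydroxyl is deprotonated first, a second equivalent adds once, and the chelated adduct 10 survives until the acidic quench, which keeps the liberated amine protonated and away from the new vinyl ketone.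

Step 5
Reactants: 11 β-hydroxy vinyl ketone; 12 tiglaldehyde [(E)-2-methylbut-2-enal]
Product: 14 (2R,3S,4S)-4-hydroxy-1-[(4-methoxybenzyl)oxy]-3-(propan-2-yl)hex-5-en-2-yl (E)-2-methylbut-2-enoate, via samarium-bound hemiacetal 13 (not isolated)
Conditions: 12 (6 equiv), SmI2 (0.3 equiv, premixed with 12), THF, −10 °C
Reagents that add atoms: none
Why: Evans–Tishchenko reduction, in which O6 adds to tiglaldehyde, trivalent samarium ties hemiacetal 13 to the C4 ketone, and hydride passes intramolecularly through a chair-like bicyclic transition state to the face that gives the 1,3-anti (4S) carbinol, the oxidised aldehyde staying on O6 as the E-configured tiglate.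

Step 6
Reactants: 14 O6-tiglate with free O4–H; 15 angelic acid [(Z)-2-methylbut-2-enoic acid]
Product: 17 (3S,4S,5R)-6-[(4-methoxybenzyl)oxy]-5-{[(E)-2-methylbut-2-enoyl]oxy}-4-(propan-2-yl)hex-1-en-3-yl (Z)-2-methylbut-2-enoate, via mixed angelic anhydride 16 (not isolated)
Conditions: 15, 2,4,6-Cl3C6H2COCl, Et3N, toluene, rt; then 14, 80 °C
Reagents that add atoms: none
Why: Yamaguchi-type mixed-anhydride esterification run without a nucleophilic catalyst, in which the ortho-chlorines shield the aroyl carbonyl so that the only free hydroxyl attacks the angeloyl carbonyl of 16, leaving out 4-dimethylaminopyridine avoids the addition–elimination path from angelate to tiglate, and C4 keeps its configuration because its C–O bond is not broken.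

Step 7
Reactants: 17 bis-ester p-methoxybenzyl ether
Product: 18 (3S,4S,5R)-6-hydroxy-5-{[(E)-2-methylbut-2-enoyl]oxy}-4-(propan-2-yl)hex-1-en-3-yl (Z)-2-methylbut-2-enoate
Conditions: DDQ (1.3 equiv), CH2Cl2/pH 7 buffer, 0 °C
Reagents that add atoms: none
Why: Oxidative p-methoxybenzyl ether cleavage, in which DDQ abstracts hydride only from the electron-rich benzylic position, water traps the oxocarbenium ion, and the neutral medium discourages a 1,2-shift of the tiglate to the new primary hydroxyl.

Step 8
Reactants: 18 primary alcohol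
Product: 19 (3S,4S,5R)-5-{[(E)-2-methylbut-2-enoyl]oxy}-6-oxo-4-(propan-2-yl)hex-1-en-3-yl (Z)-2-methylbut-2-enoate
Conditions: Dess–Martin periodinane (1.3 equiv), CH2Cl2, 0 °C to rt
Reagents that add atoms: none
Why: Dess–Martin oxidation stops at the aldehyde and involves no base, so the α-acyloxy stereocentre C6 should not epimerise.

Step 9
Reactants: 20 2-bromoallyl alcohol
Product: 21 [(2-bromoprop-2-en-1-yl)oxy](tert-butyl)dimethylsilane
Conditions: TBSCl, imidazole, CH2Cl2, 0 °C to rt
Reagents that add atoms: tert-butyldimethylsilyl chloride, CC(C)(C)[Si](C)(C)Cl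
Why: Imidazole-promoted silylation of a primary allylic alcohol is routine, and the vinyl bromide is inert to it.

Step 10
Reactants: 19 α-acyloxy aldehyde; 21 2-bromoallyl silyl ether
Product: 23 (3S,4S,5R,6RS)-7-{[(tert-butyldimethylsilyl)oxy]methyl}-6-hydroxy-5-{[(E)-2-methylbut-2-enoyl]oxy}-4-(propan-2-yl)octa-1,7-dien-3-yl (Z)-2-methylbut-2-enoate, via alkenylchromium dichloride 22 (not isolated)
Conditions: CrCl2 (4 equiv), NiCl2 (2 mol %), DMF, rt; aqueous work-up
Reagents that add atoms: none
Why: Nozaki–Hiyama–Kishi coupling, in which zerovalent nickel inserts into the C–Br bond, transmetallation gives 22, and this reagent adds only to the aldehyde to give a weakly basic trivalent chromium alkoxide that should trigger neither ester attack, acyl migration nor oxygen-to-carbon silyl transfer, the C1 carbinol forming as an epimer mixture that step 11 erases.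

Step 11
Reactants: 23 allylic alcohol (C1 epimers)
Product: 24 (3S,4S,5R)-7-{[(tert-butyldimethylsilyl)oxy]methyl}-5-{[(E)-2-methylbut-2-enoyl]oxy}-6-oxo-4-(propan-2-yl)octa-1,7-dien-3-yl (Z)-2-methylbut-2-enoate
Conditions: Dess–Martin periodinane (1.5 equiv), CH2Cl2, 0 °C to rt
Reagents that add atoms: none
Why: Dess–Martin oxidation converges both allylic alcohol epimers on one α-methylene ketone without base, so C6 stays intact.

Step 12
Reactants: 24 acyclic dienone
Product: 25 (1S,5R,6S)-3-{[(tert-butyldimethylsilyl)oxy]methyl}-5-{[(E)-2-methylbut-2-enoyl]oxy}-4-oxo-6-(propan-2-yl)cyclohex-2-en-1-yl (Z)-2-methylbut-2-enoate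
Conditions: second-generation Hoveyda–Grubbs catalyst, RuCl2(H2IMes)(=CH-C6H4-2-OiPr) (10 mol %), toluene (0.003 M), 80 °C, argon sparge
Reagents that add atoms: none
Why: Ring-closing alkene metathesis, in which the ruthenium benzylidene first exchanges with the monosubstituted C3 vinyl group, the C3 alkylidene adds across the C2 methylene in a [2+2] step, and cycloreversion of the ruthenacyclobutane forms C2=C3 and passes on a methylidene, so that ethene is the only co-product. The closest known reaction type is the closure of 2-substituted cyclohex-2-enones from 1,1-disubstituted α-methylene ketones that carry a remote, allylically oxygenated vinyl group, using N-heterocyclic-carbene ruthenium catalysts. The single ring closes as a six-membered carbocycle by intramolecular metathesis of a 1,7-diene, and the ring size allows only the endocyclic cis alkene. No stereocentre is formed, and C4, C5 and C6 lie outside the reacting carbons and meet neither acid nor base, so the triad should pass through unchanged. The step needs chemoselectivity, namely initiation at the vinyl group rather than the enone, no reaction of the two trisubstituted ester-conjugated butenoate alkenes, and cyclisation rather than dimerisation; the substitution pattern of the four alkenes secures the first two, and high dilution with removal of ethene secures the third. The C5/C6 syn and C4/C5 anti arrangement lets the chain fold into a half-chair with isopropyl and O6 equatorial and O4 pseudoaxial, which brings the two termini together.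

Step 13
Reactants: 25 silyl-protected cyclohexenone
Product: 26 (1S,5R,6S)-3-(hydroxymethyl)-5-{[(E)-2-methylbut-2-enoyl]oxy}-4-oxo-6-(propan-2-yl)cyclohex-2-en-1-yl (Z)-2-methylbut-2-enoate
Conditions: HF·pyridine, pyridine, THF, 0 °C to rt
Reagents that add atoms: none
Why: Cleavage of a primary silyl ether with pyridine-buffered HF is mildly acidic, and under these conditions both enoate esters, the γ-acyloxy enone and the enolisable C6 centre should be stable.

Compound list
1 | (R)-4-benzyloxazolidin-2-one | O=C1N[C@H](Cc2ccccc2)CO1 | starting material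
2 | isovaleryl chloride | CC(C)CC(Cl)=O | starting material
3 | N-lithio-(R)-4-benzyloxazolidin-2-one | [Li]N1[C@H](Cc2ccccc2)COC1=O | intermediate
4 | (R)-4-benzyl-3-(3-methylbutanoyl)oxazolidin-2-one | CC(C)CC(=O)N1[C@H](Cc2ccccc2)COC1=O | intermediate
5 | [(4-methoxybenzyl)oxy]acetaldehyde | COc1ccc(COCC=O)cc1 | starting material
6 | Z-dibutylboron enolate of 4 | CCCCB(CCCC)O/C(=C\C(C)C)N1[C@H](Cc2ccccc2)COC1=O | intermediate
7 | O6-dibutylboron aldolate of 8 | O=C1OC[C@@H](Cc2ccccc2)N1C(=O)[C@H](C(C)C)[C@@H](OB(CCCC)CCCC)COCc1ccc(OC)cc1 | intermediate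
8 | (R)-4-benzyl-3-{(2R,3R)-3-hydroxy-4-[(4-methoxybenzyl)oxy]-2-(propan-2-yl)butanoyl}oxazolidin-2-one | O=C1OC[C@@H](Cc2ccccc2)N1C(=O)[C@H](C(C)C)[C@@H](O)COCc1ccc(OC)cc1 | intermediate
9 | (2R,3R)-3-hydroxy-N-methoxy-4-[(4-methoxybenzyl)oxy]-N-methyl-2-(propan-2-yl)butanamide | CON(C)C(=O)[C@H](C(C)C)[C@@H](O)COCc1ccc(OC)cc1 | intermediate
10 | bis(bromomagnesium) tetrahedral adduct of 9 and the vinyl reagent | C=CC(O[Mg]Br)(N(C)OC)[C@H](C(C)C)[C@@H](O[Mg]Br)COCc1ccc(OC)cc1 | intermediate
11 | (4R,5R)-5-hydroxy-6-[(4-methoxybenzyl)oxy]-4-(propan-2-yl)hex-1-en-3-one | C=CC(=O)[C@H](C(C)C)[C@@H](O)COCc1ccc(OC)cc1 | intermediate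
12 | tiglaldehyde, (E)-2-methylbut-2-enal | C/C=C(\C)C=O | starting material
13 | O6 hemiacetal of 11 and 12, held on trivalent samarium (drawn metal-free) | C=CC(=O)[C@H](C(C)C)[C@@H](OC(O)/C(C)=C/C)COCc1ccc(OC)cc1 | intermediate
14 | (2R,3S,4S)-4-hydroxy-1-[(4-methoxybenzyl)oxy]-3-(propan-2-yl)hex-5-en-2-yl (E)-2-methylbut-2-enoate (target numbering 4S,5S,6R) | C=C[C@H](O)[C@H](C(C)C)[C@@H](OC(=O)/C(C)=C/C)COCc1ccc(OC)cc1 | intermediate
15 | angelic acid, (Z)-2-methylbut-2-enoic acid | C/C=C(/C)C(=O)O | starting material
16 | angelic 2,4,6-trichlorobenzoic anhydride | C/C=C(/C)C(=O)OC(=O)c1c(Cl)cc(Cl)cc1Cl | intermediate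
17 | (3S,4S,5R)-6-[(4-methoxybenzyl)oxy]-5-{[(E)-2-methylbut-2-enoyl]oxy}-4-(propan-2-yl)hex-1-en-3-yl (Z)-2-methylbut-2-enoate | C=C[C@H](OC(=O)/C(C)=C\C)[C@H](C(C)C)[C@@H](OC(=O)/C(C)=C/C)COCc1ccc(OC)cc1 | intermediate
18 | (3S,4S,5R)-6-hydroxy-5-{[(E)-2-methylbut-2-enoyl]oxy}-4-(propan-2-yl)hex-1-en-3-yl (Z)-2-methylbut-2-enoate | C=C[C@H](OC(=O)/C(C)=C\C)[C@H](C(C)C)[C@@H](OC(=O)/C(C)=C/C)CO | intermediate
19 | (3S,4S,5R)-5-{[(E)-2-methylbut-2-enoyl]oxy}-6-oxo-4-(propan-2-yl)hex-1-en-3-yl (Z)-2-methylbut-2-enoate | C=C[C@H](OC(=O)/C(C)=C\C)[C@H](C(C)C)[C@@H](OC(=O)/C(C)=C/C)C=O | intermediate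
20 | 2-bromoallyl alcohol | OCC(Br)=C | starting material
21 | [(2-bromoprop-2-en-1-yl)oxy](tert-butyl)dimethylsilane | C=C(Br)CO[Si](C)(C)C(C)(C)C | intermediate
22 | {3-[(tert-butyldimethylsilyl)oxy]prop-1-en-2-yl}chromium dichloride | C=C([Cr](Cl)Cl)CO[Si](C)(C)C(C)(C)C | intermediate
23 | (3S,4S,5R,6RS)-7-{[(tert-butyldimethylsilyl)oxy]methyl}-6-hydroxy-5-{[(E)-2-methylbut-2-enoyl]oxy}-4-(propan-2-yl)octa-1,7-dien-3-yl (Z)-2-methylbut-2-enoate | C=C[C@H](OC(=O)/C(C)=C\C)[C@H](C(C)C)[C@@H](OC(=O)/C(C)=C/C)C(O)C(=C)CO[Si](C)(C)C(C)(C)C | intermediate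
24 | (3S,4S,5R)-7-{[(tert-butyldimethylsilyl)oxy]methyl}-5-{[(E)-2-methylbut-2-enoyl]oxy}-6-oxo-4-(propan-2-yl)octa-1,7-dien-3-yl (Z)-2-methylbut-2-enoate | C=C[C@H](OC(=O)/C(C)=C\C)[C@H](C(C)C)[C@@H](OC(=O)/C(C)=C/C)C(=O)C(=C)CO[Si](C)(C)C(C)(C)C | intermediate
25 | (1S,5R,6S)-3-{[(tert-butyldimethylsilyl)oxy]methyl}-5-{[(E)-2-methylbut-2-enoyl]oxy}-4-oxo-6-(propan-2-yl)cyclohex-2-en-1-yl (Z)-2-methylbut-2-enoate | C/C=C(/C)C(=O)O[C@H]1C=C(CO[Si](C)(C)C(C)(C)C)C(=O)[C@H](OC(=O)/C(C)=C/C)[C@H]1C(C)C | intermediate
26 | (1S,5R,6S)-3-(hydroxymethyl)-5-{[(E)-2-methylbut-2-enoyl]oxy}-4-oxo-6-(propan-2-yl)cyclohex-2-en-1-yl (Z)-2-methylbut-2-enoate (CNP0293256.3) | C/C=C(/C)C(=O)O[C@H]1C=C(CO)C(=O)[C@H](OC(=O)/C(C)=C/C)[C@H]1C(C)C | target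

Total step count: 13. Longest linear sequence: 12 (steps 1–8 and 10–13, from 1 to 26).

Steps most likely to fail

Step 5 carries three risks.
- The vinyl ketone may be lost to single-electron reduction or oligomerisation before hydride transfer.
- Hemiacetal formation with a conjugated, α-branched aldehyde beside an axially placed isopropyl group may be slow.
- The tiglate may drift from O6 to O4 on long exposure.

The fallback separates acylation from reduction and replaces substrate direction by catalyst control. It sets out from 11. O6 is acylated with tigloyl chloride and pyridine in CH2Cl2 at 0 °C to give the β-tigloyloxy vinyl ketone F1. Its carbonyl is then reduced in the 1,2 sense with catecholborane and the 2-methyl-CBS-oxazaborolidine, using the enantiomer that gives the (4S) carbinol, in toluene at −78 °C (Corey–Bakshi–Shibata reduction). The branched C5 carbon is taken as the large substituent. The sequence comes back to the route at 14.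

In step 12 the electron-poor, 1,1-disubstituted C2 methylene may engage the C3 alkylidene too slowly. Catalyst decay, dimerisation at the vinyl terminus or migration of the allylic alkene could then take over. The fallback changes the oxidation level at which the ring closes and sets out from 23. There the C2 methylene belongs to an electron-neutral allylic alcohol whose free hydroxyl should assist metathesis. The second-generation Grubbs catalyst, RuCl2(H2IMes)(PCy3)(=CHPh), in CH2Cl2 at 40 °C should give the cyclohexenol F2 as its C1 epimers. Dess–Martin oxidation of the allylic carbinol then comes back to the route at 25.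

In step 6 acylation of the hindered O4 may be slow at 80 °C. That would give time for Z-to-E isomerisation of the angeloyl unit and for a 1,3-shift of the tiglate that would scramble the ester positions. The fallback builds the Z alkene on the substrate instead of transferring it and sets out from 14. O4 is esterified at 0 °C with the more reactive, non-conjugated 2-[bis(2,2,2-trifluoroethoxy)phosphoryl]propanoic acid (N,N'-dicyclohexylcarbodiimide, catalytic 4-dimethylaminopyridine, CH2Cl2) to give the O4 phosphonopropionate F3. Still–Gennari olefination with KN(SiMe3)2, 18-crown-6 and acetaldehyde in THF at −78 °C should then form the Z-trisubstituted enoate. The sequence comes back to the route at 17.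

Further compounds
F1 | step 5 | (2R,3R)-1-[(4-methoxybenzyl)oxy]-4-oxo-3-(propan-2-yl)hex-5-en-2-yl (E)-2-methylbut-2-enoate | C=CC(=O)[C@H](C(C)C)[C@@H](OC(=O)/C(C)=C/C)COCc1ccc(OC)cc1
F2 | step 12 | (1S,4RS,5R,6S)-3-{[(tert-butyldimethylsilyl)oxy]methyl}-4-hydroxy-5-{[(E)-2-methylbut-2-enoyl]oxy}-6-(propan-2-yl)cyclohex-2-en-1-yl (Z)-2-methylbut-2-enoate | C/C=C(/C)C(=O)O[C@H]1C=C(CO[Si](C)(C)C(C)(C)C)C(O)[C@H](OC(=O)/C(C)=C/C)[C@H]1C(C)C
F3 | step 6 | (3S,4S,5R)-6-[(4-methoxybenzyl)oxy]-5-{[(E)-2-methylbut-2-enoyl]oxy}-4-(propan-2-yl)hex-1-en-3-yl 2-[bis(2,2,2-trifluoroethoxy)phosphoryl]propanoate | C=C[C@H](OC(=O)C(C)P(=O)(OCC(F)(F)F)OCC(F)(F)F)[C@H](C(C)C)[C@@H](OC(=O)/C(C)=C/C)COCc1ccc(OC)cc1
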